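**Plan**
- Retrosynthesis: the first cut is one C–CH3 bond at C6 of the cyclohexadienone ring (ring A), which turns aspidin into an all-aromatic diarylmethane. The next cuts are the bridge CH2–C(ring A) bond, the two butanoyl C–aryl bonds, the O–CH3 bond and the formyl C–aryl bond of ring B.
- Enabling feature: C6 of ring A, the only sp3 ring atom, lies between C1=O and C5–OH of a 1,3,5-trioxygenated six-membered ring. Ring A is therefore the C-methylated keto form of a 2,4,6-trihydroxy-3-methylphenyl ketone. In ring B the OMe is para to the bridge carbon.
- Forward: both rings come from 2,4,6-trihydroxytoluene. Ring A arm: butanoylation. Ring B arm: formylation (the formyl is the future bridge carbon and steers O-methylation to its para OH), O-methylation, butanoylation.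
- The chain is joined by reducing the formyl group and trapping the derived ortho-quinone methide with the ring A arene. No ring is closed; ring A is dearomatised last by C-methylation.
- The dimethyl-dienone ring is thus never a separate building block, is not built from acyclic pieces, and the bridge carbon does not come from a ring methyl group.
- Stereochemistry: none to set.

Key step: step 6

Remark: aspidin has no stereocentre (the sp3 ring carbon carries two identical methyl groups), so the request for a single enantiomer imposes no requirement. The target is named and drawn in the tautomeric form of the given SMILES.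

**Step 1**
Reactants: 1 2,4,6-trihydroxytoluene (2-methylbenzene-1,3,5-triol)
Product: 2 1-(2,4,6-trihydroxy-3-methylphenyl)butan-1-one
Conditions: PrCOCl (1.05 equiv), AlCl3 (3 equiv), PhNO2–CH2Cl2, 0 °C → rt; aq HCl
Reagents that add atoms: butanoyl chloride, CCCC(=O)Cl
Why: Friedel–Crafts C-acylation at one of the two equivalent free ring carbons of the phloroglucinol; the first acyl group deactivates the ring, so monoacylation should prevail.

**Step 2**
Reactants: 1 2,4,6-trihydroxytoluene
Product: 3 2,4,6-trihydroxy-3-methylbenzaldehyde
Conditions: POCl3 (1.1 equiv), DMF (1.2 equiv), EtOAc, 0 °C → rt; then H2O, 60 °C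
Reagents that add atoms: N,N-dimethylformamide, CN(C)C=O; water, O
Why: Vilsmeier–Haack formylation of the electron-rich arene at one of its two equivalent free positions, the aldehyde being released on hydrolysis of the iminium salt.

**Step 3**
Reactants: 3 2,4,6-trihydroxy-3-methylbenzaldehyde
Product: 4 2,6-dihydroxy-4-methoxy-3-methylbenzaldehyde
Conditions: Me2SO4 (1.0 equiv), K2CO3 (1.0 equiv), acetone, 0 °C → rt
Reagents that add atoms: dimethyl sulfate, COS(=O)(=O)OC
Why: Williamson O-methylation with one equivalent of base should go to the OH para to the formyl group, which is the most acidic and the only one not hydrogen-bonded to the carbonyl, as in the known para-selective monomethylation of 2,4,6-trihydroxyaryl carbonyl compounds.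

**Step 4**
Reactants: 4 2,6-dihydroxy-4-methoxy-3-methylbenzaldehyde
Product: 5 3-butanoyl-2,6-dihydroxy-4-methoxy-5-methylbenzaldehyde
Conditions: (PrCO)2O (1.5 equiv), BF3·OEt2 (5 equiv), 60 °C; then MeOH–H2O, 50 °C
Reagents that add atoms: butanoic anhydride, CCCC(=O)OC(=O)CCC
Why: BF3-mediated Friedel–Crafts acylation at the only unsubstituted ring carbon (ortho to OMe and OH, para to OH), of the kind that converts monoacylphloroglucinols into 2,4-diacylphloroglucinols; BF3 does not cleave the aryl methyl ether, and the aqueous methanol work-up should hydrolyse boron chelates and any O-acyl or acylal by-products.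

**Step 5**
Reactants: 5 3-butanoyl-2,6-dihydroxy-4-methoxy-5-methylbenzaldehyde; 2 1-(2,4,6-trihydroxy-3-methylphenyl)butan-1-one (2.0 equiv)
Product: 8 1-[3-[(3-butanoyl-2,6-dihydroxy-4-methoxy-5-methylphenyl)methyl]-2,4,6-trihydroxy-5-methylphenyl]butan-1-one, via benzylic alcohol 6 (not isolated), via ortho-quinone methide 7 (not isolated)
Conditions: NaBH4 (0.5 equiv), THF–EtOH, −20 °C; acetone; then 2 (2.0 equiv), AcOH, −20 °C → rt
Reagents that add atoms: none
Why: borohydride should reduce the aldehyde faster than the chelated aryl ketone to give the 2-hydroxybenzyl alcohol, which under mild acid loses water to the ortho-quinone methide and is captured at the single free, doubly OH-flanked ring carbon of 2 (Friedel–Crafts-type conjugate addition); the electrophile is fully substituted and cannot alkylate itself at carbon, so only the cross-coupled diarylmethane can form by C–C bonding.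

**Step 6**
Reactants: 8 1-[3-[(3-butanoyl-2,6-dihydroxy-4-methoxy-5-methylphenyl)methyl]-2,4,6-trihydroxy-5-methylphenyl]butan-1-one
Product: 9 aspidin, 2-butanoyl-4-[(3-butanoyl-2,6-dihydroxy-4-methoxy-5-methylphenyl)methyl]-3,5-dihydroxy-6,6-dimethylcyclohexa-2,4-dien-1-one
Conditions: NaOMe (4 equiv), MeI (1.1 equiv), MeOH, N2, −10 → 0 °C; then 1 M HCl
Reagents that add atoms: iodomethane, CI
Why: NaOMe turns the trihydroxy ring of 8 (the aromatic tautomer of a cyclic β-triketone) into its polyanion, which attacks MeI in an SN2 step through the methyl-bearing ring carbon C5, so that this carbon becomes the sp3 C(CH3)2 atom and the ring is locked as the dihydroxy-dimethylcyclohexadienone of 9. The closest known reaction type is the classical nuclear C-methylation (alkylative dearomatisation with MeI/NaOMe/MeOH) of C-alkylated acylphloroglucinols to gem-dialkyl cyclohexadienones. No ring is closed and no stereocentre arises, because the new quaternary carbon bears two identical methyl groups. The step needs C- over O-methylation, the trihydroxy ring over the methoxy ring, C5 over C3 and C1, and a single methylation: the protic medium and sodium counter-ion favour attack through carbon; the methoxy ring has one oxygen capped and only hindered, ketone-conjugated phenoxides, so it cannot reach a stable triketone; C1 carries the electron-withdrawing butanoyl group and C3 the bulky 2,6-disubstituted benzyl group, which leaves C5 as the least hindered nucleophilic carbon. The product is a vinylogous acid that is deprotonated at once to a delocalised anion of low nucleophilicity, which together with 1.1 equiv of MeI at or below 0 °C should limit over-methylation and leave little time for base-induced scission of the methylene bridge.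

**Compound list**
1 | 2,4,6-trihydroxytoluene (2-methylbenzene-1,3,5-triol) | Cc1c(O)cc(O)cc1O | starting material
2 | 1-(2,4,6-trihydroxy-3-methylphenyl)butan-1-one | CCCC(=O)c1c(O)cc(O)c(C)c1O | intermediate
3 | 2,4,6-trihydroxy-3-methylbenzaldehyde | Cc1c(O)cc(O)c(C=O)c1O | intermediate
4 | 2,6-dihydroxy-4-methoxy-3-methylbenzaldehyde | COc1cc(O)c(C=O)c(O)c1C | intermediate
5 | 3-butanoyl-2,6-dihydroxy-4-methoxy-5-methylbenzaldehyde | CCCC(=O)c1c(O)c(C=O)c(O)c(C)c1OC | intermediate
6 | 1-[2,4-dihydroxy-3-(hydroxymethyl)-6-methoxy-5-methylphenyl]butan-1-one (benzylic alcohol, not isolated) | CCCC(=O)c1c(O)c(CO)c(O)c(C)c1OC | intermediate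
7 | 4-butanoyl-3-hydroxy-5-methoxy-6-methyl-2-methylidenecyclohexa-3,5-dien-1-one (ortho-quinone methide, not isolated) | CCCC(=O)C1=C(O)C(=C)C(=O)C(C)=C1OC | intermediate
8 | 1-[3-[(3-butanoyl-2,6-dihydroxy-4-methoxy-5-methylphenyl)methyl]-2,4,6-trihydroxy-5-methylphenyl]butan-1-one | CCCC(=O)c1c(O)c(C)c(O)c(Cc2c(O)c(C)c(OC)c(C(=O)CCC)c2O)c1O | intermediate
9 | aspidin, 2-butanoyl-4-[(3-butanoyl-2,6-dihydroxy-4-methoxy-5-methylphenyl)methyl]-3,5-dihydroxy-6,6-dimethylcyclohexa-2,4-dien-1-one | CCCC(=O)C1=C(O)C(Cc2c(O)c(C)c(OC)c(C(=O)CCC)c2O)=C(O)C(C)(C)C1=O | target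

**Count**
Total steps: 6. Longest linear sequence: 5 steps (1 → 3 → 4 → 5 → 8 → 9); step 1 is a one-step branch.

**Steps most likely to fail**

Step 6. The methylation may go to the benzyl-bearing ring carbon or to oxygen, may occur twice, or the base may cleave and scramble the methylene bridge. The fallback sets out from 5 and comes back at 9, bringing the quaternary carbon in on a ring that carries no butanoyl group. Commercial 1-(2,4,6-trihydroxyphenyl)ethan-1-one would be gem-dimethylated (MeI, NaOMe, MeOH) to 2-acetyl-3,5-dihydroxy-4,4-dimethylcyclohexa-2,5-dien-1-one F1 and deacetylated with hot aqueous H2SO4 to filicinic acid, 3,5-dihydroxy-4,4-dimethylcyclohexa-2,5-dien-1-one F2. Aldehyde 5 would be reduced as in step 5, and the quinone methide 7 trapped by an excess of F2 to give 2-[(3-butanoyl-2,6-dihydroxy-4-methoxy-5-methylphenyl)methyl]-3,5-dihydroxy-4,4-dimethylcyclohexa-2,5-dien-1-one F3. Direct BF3·OEt2-mediated C-butanoylation of the one remaining ring CH of F3 with butanoic anhydride should then give 9.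

Step 5. Residual hydride may reduce the quinone methide on to a methyl group, the ketone may be reduced, or the quinone methide may dimerise before it is trapped. The fallback sets out from 5 and comes back at 8, generating the quinone methide without hydride present. Reductive amination of 5 with piperidine and NaBH(OAc)3 should give the Mannich base 1-[2,4-dihydroxy-6-methoxy-5-methyl-3-(piperidin-1-ylmethyl)phenyl]butan-1-one F4. Heating F4 with 2 in dioxane at 90 °C should expel the amine, form 7 and deliver 8.

Step 4. The formyl-deactivated ring may fail to acylate, or the Lewis acid may attack the aldehyde or cleave the methyl ether. The fallback sets out from 4 and comes back at 8, postponing the ring B acylation until after the union. Under the conditions of step 5, 4 would be reduced to 2-(hydroxymethyl)-5-methoxy-4-methylbenzene-1,3-diol F5, ionised to 3-hydroxy-5-methoxy-6-methyl-2-methylidenecyclohexa-3,5-dien-1-one F6 and trapped by 2 (3 equiv) to give 1-[3-[(2,6-dihydroxy-4-methoxy-3-methylphenyl)methyl]-2,4,6-trihydroxy-5-methylphenyl]butan-1-one F7. The methoxy ring of F7 is no longer deactivated by a formyl group, so butanoic anhydride and BF3·OEt2 at rt should acylate its only free ring carbon to give 8.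

**Further compounds**
F1 | step 6 | 2-acetyl-3,5-dihydroxy-4,4-dimethylcyclohexa-2,5-dien-1-one | CC(=O)C1=C(O)C(C)(C)C(O)=CC1=O
F2 | step 6 | filicinic acid, 3,5-dihydroxy-4,4-dimethylcyclohexa-2,5-dien-1-one | CC1(C)C(O)=CC(=O)C=C1O
F3 | step 6 | 2-[(3-butanoyl-2,6-dihydroxy-4-methoxy-5-methylphenyl)methyl]-3,5-dihydroxy-4,4-dimethylcyclohexa-2,5-dien-1-one | CCCC(=O)c1c(O)c(CC2=C(O)C(C)(C)C(O)=CC2=O)c(O)c(C)c1OC
F4 | step 5 | 1-[2,4-dihydroxy-6-methoxy-5-methyl-3-(piperidin-1-ylmethyl)phenyl]butan-1-one | CCCC(=O)c1c(O)c(CN2CCCCC2)c(O)c(C)c1OC
F5 | step 4 | 2-(hydroxymethyl)-5-methoxy-4-methylbenzene-1,3-diol | COc1cc(O)c(CO)c(O)c1C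
F6 | step 4 | 3-hydroxy-5-methoxy-6-methyl-2-methylidenecyclohexa-3,5-dien-1-one | C=C1C(O)=CC(OC)=C(C)C1=O
F7 | step 4 | 1-[3-[(2,6-dihydroxy-4-methoxy-3-methylphenyl)methyl]-2,4,6-trihydroxy-5-methylphenyl]butan-1-one | CCCC(=O)c1c(O)c(C)c(O)c(Cc2c(O)cc(OC)c(C)c2O)c1O
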